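**Plan**

1. Retrosynthesis first cuts the C6–OMe bond (ketal exchange through a separable chiral ketal). It then cuts both C–O bonds of the peroxide (C3–O and C6–O), which takes the six-membered 3,6-dihydro-1,2-dioxine ring, minus O2, back to the four-membered ring of a cyclobut-2-en-1-ol in which C3 and C6 are joined by a σ-bond.
2. The enabling feature is the C3–C4=C5–C6 unit of the dioxine: C6 at the ketone (hemiketal) level, C3 allylic and peroxidised, C4=C5 cis. Strain-driven β-scission of a tertiary cyclobutenyl alkoxide followed by O2 capture at the resulting allylic radical delivers exactly this, and the cis ring olefin becomes the Z olefin needed for hemiketal closure.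
3. Further cuts: the ring C=C (selenoxide elimination), C6–C7 (hexadecyl Grignard addition) and C3–CH2CO2Me (α-alkylation of cyclobutanone).
4. Forward order: cyclobutanone → acetate arm → α′-selenide → hexadecyl carbinol → cyclobutene → carboxylate → O2 insertion (four → six ring atoms) → ketals.
5. Stereochemistry: all cyclobutane stereocentres are erased in the ring expansion. C3 arises racemic and is resolved as the diastereomeric (S)-1-phenylethyl ketals. C6 is set last under thermodynamic (anomeric) control, with OMe cis to the C3 side chain.

Key step: step 7

Remark: 5, 6, 8, 10 and 11 are racemic (6, 8, 10 and 11 also diastereomer mixtures), which is harmless because every cyclobutane stereocentre is destroyed in step 7; any cis-fused γ-lactone formed from 8 or 10 is opened to 11 in step 6.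

**Step 1**
Reactants: 1 cyclobutanone
Product: 2 cyclobutanone N,N-dimethylhydrazone
Conditions: Me2NNH2, AcOH (cat.), EtOH, reflux
Reagents that add atoms: 1,1-dimethylhydrazine CN(C)N
Why: Acid-catalysed condensation of a ketone with an unsymmetrical hydrazine (hydrazone formation) is general and provides the aza-enolate precursor needed because cyclobutanone enolates self-condense on direct alkylation.

**Step 2**
Reactants: 2 cyclobutanone N,N-dimethylhydrazone; 3 methyl bromoacetate
Product: 5 methyl 2-(2-oxocyclobutyl)acetate, via alkylated hydrazone 4 (not isolated)
Conditions: LiN(iPr)2 (LDA), THF, 0 °C; then 3, −78 °C → rt; then satd aq. oxalic acid, Et2O, rt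
Reagents that add atoms: water O
Why: Deprotonation of the N,N-dimethylhydrazone and SN2 alkylation of the aza-enolate with an α-bromo ester (hydrazone alkylation) followed by mild oxalic acid hydrolysis should give the mono-alkylated ketone without touching the methyl ester; the new stereocentre is racemic and is erased in step 7.

**Step 3**
Reactants: 5 methyl 2-(2-oxocyclobutyl)acetate
Product: 6 methyl 2-[2-oxo-3-(phenylselanyl)cyclobutyl]acetate
Conditions: LiN(iPr)2 (LDA), THF, −78 °C; then PhSeCl, −78 °C
Reagents that add atoms: benzeneselenenyl chloride Cl[Se]c1ccccc1
Why: Kinetic deprotonation with a hindered amide base at −78 °C should occur at the less substituted α′-methylene of the ketone (far more acidic than the ester α-hydrogens) and the enolate is trapped by the selenium electrophile (α-selenenylation of a ketone enolate); the relative configuration is irrelevant.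

**Step 4**
Reactants: 6 methyl 2-[2-oxo-3-(phenylselanyl)cyclobutyl]acetate; 7 1-bromohexadecane
Product: 8 methyl 2-[2-hexadecyl-2-hydroxy-3-(phenylselanyl)cyclobutyl]acetate
Conditions: 7, Mg, THF, reflux; then LaCl3·2LiCl (cat.) and 6, THF, −78 °C; H2O quench at −78 °C
Reagents that add atoms: none
Why: Grignard 1,2-addition to the strained and therefore very electrophilic cyclobutanone carbonyl at −78 °C should outrun attack on the methyl ester, with LaCl3·2LiCl suppressing enolisation and attack at selenium; the configuration of the new carbinol centre is irrelevant because it becomes the C6 carbonyl in step 7.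

**Step 5**
Reactants: 8 methyl 2-[2-hexadecyl-2-hydroxy-3-(phenylselanyl)cyclobutyl]acetate
Product: 10 methyl 2-(2-hexadecyl-2-hydroxycyclobut-3-en-1-yl)acetate, via selenoxide 9 (not isolated)
Conditions: 30% aq. H2O2, pyridine, CH2Cl2, 0 °C → rt
Reagents that add atoms: none
Why: Oxidation of the selenide and syn-elimination of the selenoxide (selenoxide elimination) can only take a hydrogen from the ring methylene because the other neighbour is the fully substituted carbinol carbon, so the cyclobutene should form regiospecifically at or below room temperature, where the cyclobutenol does not yet open electrocyclically.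

**Step 6**
Reactants: 10 methyl 2-(2-hexadecyl-2-hydroxycyclobut-3-en-1-yl)acetate
Product: 11 lithium 2-(2-hexadecyl-2-hydroxycyclobut-3-en-1-yl)acetate
Conditions: LiOH (1.05 equiv), THF/H2O, 0 °C → rt; lyophilise, use crude
Reagents that add atoms: lithium hydroxide [Li+].[OH-]
Why: Saponification of the methyl ester gives a carboxylate that cannot lactonise onto the cis tertiary alcohol and whose α-hydrogens are too weakly acidic to trigger β-elimination of the peroxide formed in the next step, and it opens any lactone to the same salt.

**Step 7**
Reactants: 11 lithium 2-(2-hexadecyl-2-hydroxycyclobut-3-en-1-yl)acetate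
Product: 14 methyl 2-(6-hexadecyl-6-hydroxy-3,6-dihydro-1,2-dioxin-3-yl)acetate, via open-chain hydroperoxide 12 (not isolated), via lithium dioxinol carboxylate 13 (not isolated)
Conditions: Co(acac)2 (cobalt bis(acetylacetonate), 20 mol %), O2 (1 atm), DMF, rt; then Me2SO4, rt
Reagents that add atoms: dioxygen O=O; dimethyl sulfate COS(=O)(=O)OC
Why: Proposed new method: the alkoxide of 11 on trivalent cobalt (formed from Co(acac)2 and O2) should undergo β-scission of the strained ring bond between the carbinol carbon and the carbon bearing the acetate arm, giving the ketone and a delocalised allylic radical that keeps the cis geometry of the former ring olefin; capture of triplet O2 at the carbon that carries the acetate arm and reduction of the peroxyl radical by divalent cobalt then give the Z γ-hydroperoxy enone 12, whose hydroperoxide adds to the ketone to give 13. The closest known reaction type is the Co(acac)2/O2 oxidative ring expansion of cyclobutanols to 1,2-dioxan-3-ols (and of cyclopropanols to 1,2-dioxolan-3-ols); what is new is the allylic cyclobutenol, which carries the future Z olefin of the dioxine through the event. The six-membered ring closes by 6-exo-trig addition of the hydroperoxide oxygen to the carbonyl carbon, which is possible only because the olefin is Z. C3 is created at a planar radical without control and is therefore racemic (resolved in step 8), and the hemiketal carbon C6 equilibrates. The step needs scission of the carbinol–CH(arm) bond and not of the carbinol–vinyl or carbinol–alkyl bond, which ring strain and allylic stabilisation of the radical secure, and it needs O2 capture at the γ- and not the α-carbon, which the reversibility of O2 addition to allylic radicals and the enone conjugation kept in the γ-adduct should secure; the carboxylate is then O-methylated with Me2SO4 in the same flask.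

**Step 8**
Reactants: 14 methyl 2-(6-hexadecyl-6-hydroxy-3,6-dihydro-1,2-dioxin-3-yl)acetate; 15 (S)-1-phenylethanol
Product: 16 methyl 2-[(3S)-6-hexadecyl-6-[(1S)-1-phenylethoxy]-3,6-dihydro-1,2-dioxin-3-yl]acetate
Conditions: 15 (5 equiv), TsOH·H2O (cat.), 4 Å molecular sieves, CH2Cl2, 0 °C → rt; chromatography on SiO2
Reagents that add atoms: none
Why: Acid-catalysed exchange at the peroxy hemiketal carbon through the allylic peroxycarbenium ion (ketalisation) installs an enantiopure alkoxy group without touching C3, so the two C3 enantiomers become diastereomers that are separated on silica; the (3S) pair, identified by correlation with 17, is taken on as a C6 epimer mixture (resolution through a covalent chiral auxiliary).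

**Step 9**
Reactants: 16 methyl 2-[(3S)-6-hexadecyl-6-[(1S)-1-phenylethoxy]-3,6-dihydro-1,2-dioxin-3-yl]acetate
Product: 17 6-epi-chondrillin, methyl 2-[(3S,6S)-6-hexadecyl-6-methoxy-3,6-dihydro-1,2-dioxin-3-yl]acetate
Conditions: TsOH·H2O (cat.), MeOH, 0 °C → rt; chromatography on SiO2
Reagents that add atoms: methanol CO
Why: Transketalisation in methanol through the same peroxycarbenium ion is reversible, so C6 should settle under thermodynamic control in favour of the (6S) epimer, which has the methoxy group pseudoaxial (anomeric effect) and cis to the pseudoequatorial C3 side chain; C3 is not involved and the minor (6R) epimer is separated and re-equilibrated.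

**Compound list**

1 | cyclobutanone | O=C1CCC1 | starting material
2 | cyclobutanone N,N-dimethylhydrazone | CN(C)N=C1CCC1 | intermediate
3 | methyl bromoacetate | COC(=O)CBr | starting material
4 | methyl 2-[2-(2,2-dimethylhydrazinylidene)cyclobutyl]acetate (alkylated hydrazone; racemic) | COC(=O)CC1CCC1=NN(C)C | intermediate
5 | methyl 2-(2-oxocyclobutyl)acetate (racemic) | COC(=O)CC1CCC1=O | intermediate
6 | methyl 2-[2-oxo-3-(phenylselanyl)cyclobutyl]acetate (racemic diastereomer mixture) | COC(=O)CC1CC([Se]c2ccccc2)C1=O | intermediate
7 | 1-bromohexadecane | CCCCCCCCCCCCCCCCBr | starting material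
8 | methyl 2-[2-hexadecyl-2-hydroxy-3-(phenylselanyl)cyclobutyl]acetate (racemic diastereomer mixture) | COC(=O)CC1CC([Se]c2ccccc2)C1(O)CCCCCCCCCCCCCCCC | intermediate
9 | methyl 2-[2-hexadecyl-2-hydroxy-3-(phenylseleninyl)cyclobutyl]acetate (selenoxide) | COC(=O)CC1CC([Se](=O)c2ccccc2)C1(O)CCCCCCCCCCCCCCCC | intermediate
10 | methyl 2-(2-hexadecyl-2-hydroxycyclobut-3-en-1-yl)acetate (racemic diastereomer mixture) | COC(=O)CC1C=CC1(O)CCCCCCCCCCCCCCCC | intermediate
11 | lithium 2-(2-hexadecyl-2-hydroxycyclobut-3-en-1-yl)acetate (racemic diastereomer mixture) | [Li+].[O-]C(=O)CC1C=CC1(O)CCCCCCCCCCCCCCCC | intermediate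
12 | lithium (4Z)-3-hydroperoxy-6-oxodocos-4-enoate (open-chain hydroperoxide; racemic) | [Li+].[O-]C(=O)CC(OO)/C=C\C(=O)CCCCCCCCCCCCCCCC | intermediate
13 | lithium 2-(6-hexadecyl-6-hydroxy-3,6-dihydro-1,2-dioxin-3-yl)acetate (racemic at C3, C6 epimers) | [Li+].[O-]C(=O)CC1C=CC(O)(CCCCCCCCCCCCCCCC)OO1 | intermediate
14 | methyl 2-(6-hexadecyl-6-hydroxy-3,6-dihydro-1,2-dioxin-3-yl)acetate (racemic at C3, C6 epimers) | COC(=O)CC1C=CC(O)(CCCCCCCCCCCCCCCC)OO1 | intermediate
15 | (S)-1-phenylethanol | C[C@H](O)c1ccccc1 | starting material
16 | methyl 2-[(3S)-6-hexadecyl-6-[(1S)-1-phenylethoxy]-3,6-dihydro-1,2-dioxin-3-yl]acetate (C6 epimers) | CCCCCCCCCCCCCCCCC1(O[C@@H](C)c2ccccc2)C=C[C@H](CC(=O)OC)OO1 | intermediate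
17 | 6-epi-chondrillin, methyl 2-[(3S,6S)-6-hexadecyl-6-methoxy-3,6-dihydro-1,2-dioxin-3-yl]acetate | CCCCCCCCCCCCCCCC[C@@]1(OC)C=C[C@H](CC(=O)OC)OO1 | target

**Totals**

Total step count: 9. Longest linear sequence: 9 steps (from cyclobutanone 1).

**Steps most likely to fail**

Step 7 (proposed new method). The risks are unselective oxygen capture at the α-carbon of the delocalised radical, which would lead to C–C cleavage through an α-hydroperoxy ketone, and cobalt-induced decomposition of the peroxide before hemiketal closure. The fallback uses known chemistry and sets out from 11. Warming 11 in aqueous THF (about 60 °C) should effect conrotatory electrocyclic opening of the cyclobutenol to the dienol, which ketonises and conjugates to lithium (4E)-6-oxodocos-4-enoate F1. O-Methylation with Me2SO4 in DMF gives methyl (4E)-6-oxodocos-4-enoate F2. Irradiation of F2 under O2 with tetraphenylporphyrin as sensitiser (CH2Cl2, Pyrex-filtered mercury lamp) brings about photoenolisation to the Z dienol and [4+2] addition of singlet oxygen, the established entry to 3,6-dihydro-1,2-dioxin-3-ols from enones with γ-hydrogens. The fallback comes back to the route at 14.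

Step 5. The risks are slow syn-elimination into the strained cyclobutene, re-addition of benzeneselenenic acid to the new olefin, and acid-induced ionisation of the tertiary allylic alcohol. The fallback sets out from 5 and forms the olefin before the carbonyl addition instead of after it. Kinetic enolisation and silylation (LiN(iPr)2, TMSCl, THF, −78 °C) give methyl 2-[2-(trimethylsilyloxy)cyclobut-2-en-1-yl]acetate F3. Saegusa–Ito oxidation with Pd(OAc)2 in MeCN gives methyl 2-(2-oxocyclobut-3-en-1-yl)acetate F4. Addition of hexadecylmagnesium bromide with LaCl3·2LiCl at −78 °C, with a cold quench, comes back to the route at 10.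

Step 8. The risks are incomplete ketalisation by a secondary alcohol at the fully substituted C6 and insufficient chromatographic separation of the C3-epimeric ketals. The fallback sets out from 14 and separates enantiomers instead of covalent diastereomers. Direct ketalisation (TsOH·H2O, MeOH) and removal of the C6 epimers on silica give racemic 17, that is 17 together with methyl 2-[(3R,6R)-6-hexadecyl-6-methoxy-3,6-dihydro-1,2-dioxin-3-yl]acetate F5. Preparative HPLC on a polysaccharide-based chiral stationary phase (amylose tris(3,5-dimethylphenylcarbamate)) then separates the two, and the fallback comes back to the route at 17.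

**Further compounds**

F1 | step 7 | lithium (4E)-6-oxodocos-4-enoate | [Li+].[O-]C(=O)CC/C=C/C(=O)CCCCCCCCCCCCCCCC
F2 | step 7 | methyl (4E)-6-oxodocos-4-enoate | COC(=O)CC/C=C/C(=O)CCCCCCCCCCCCCCCC
F3 | step 5 | methyl 2-[2-(trimethylsilyloxy)cyclobut-2-en-1-yl]acetate | COC(=O)CC1CC=C1O[Si](C)(C)C
F4 | step 5 | methyl 2-(2-oxocyclobut-3-en-1-yl)acetate | COC(=O)CC1C=CC1=O
F5 | step 8 | methyl 2-[(3R,6R)-6-hexadecyl-6-methoxy-3,6-dihydro-1,2-dioxin-3-yl]acetate (enantiomer of 17) | CCCCCCCCCCCCCCCC[C@]1(OC)C=C[C@@H](CC(=O)OC)OO1
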